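**Analysis of the target**

The target 14 is a 2-arylbenzofuran. Ring A (C3a to C7a) is fused to the furan ring (O1, C2, C3), and C2 carries ring B, a 2,4-dihydroxyphenyl group. Ring A is pentasubstituted, with a hydroxyl at C4, a 3-hydroxy-3-methylbutyl chain at C5, a methoxy group at C6 and hydrogen only at C7. The furan ring is fully substituted and bears the formyl group at C3. There is no stereocentre, so the problems are regiochemistry and the differentiation of four phenolic oxygens, of which only the one at C6 is a methyl ether. The sensitive groups are the C3 aldehyde (a vinylogous formate next to the C4 and C2' hydroxyls), the oxidation-prone electron-rich phenols, and the tertiary alcohol, which under acid dehydrates or closes a 2,2-dimethylchroman onto the C4 oxygen. Formylation of a preformed 2-arylbenzofuran would have to choose C3 over the equally activated C7 and over ring B, and the C5 chain must be placed between two oxygens. The strategy rests on the sequence O1–C2–C3–CHO: O1 and the formyl carbon are 1,3-related across C2. A one-carbon acetal group that protects the O1 oxygen can therefore be moved to C3 in the event that closes the furan ring, with the two alkyne carbons becoming C2 and C3.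

**Retrosynthetic reasoning**

14 to 13. The three free phenols are unveiled last by cleaving three oxygen–benzyl bonds. Free phenols of this kind would not survive the oxidation that makes the aldehyde or the metal-catalysed steps. Benzyl ethers tolerate base, the alkyne-forming step and the cross-coupling, and they leave under neutral conditions that spare the methyl ether and the tertiary alcohol.

13 to 12. The formyl group is traced back to a methoxymethyl group on C3. The forward step is a C–H oxidation of an electron-rich hetero-benzylic ether. It must act on this methylene and not on the C5 benzylic methylene or the benzyl ethers. The gain is that the C3 carbon is already in place and only its oxidation level changes.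

12 to 11. This is the central disconnection. The O1–C2 bond and the C3–CH2 bond are cut, the methoxymethyl group is returned to the O1 oxygen as an acetal, and C2 and C3 become a diaryl alkyne. Both bonds end at the two alkyne carbons, so one activation of the triple bond can form both. C3 is substituted during ring closure, so no formylation with a C3 against C7 problem arises. The forward reaction must bring the acetal oxygen onto C2 and hand its carbon group to C3 without losing it.

11 to 10. The tertiary alcohol is traced back to the trisubstituted alkene of a prenyl group. The hydration is placed here for two reasons. At earlier stages a free phenol next to the chain would close a chroman under acid, and an aldehyde or a terminal alkyne would be exposed to the radical and oxygen conditions. At this stage only ethers and a hindered internal alkyne are present.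

10 to 7 and 9. The bond between the alkyne and ring B is cut, which gives a terminal aryl alkyne 7 and an aryl bromide 9. The cut on the ring A side is not used, because a ring A halide would have to be made by halogenating between two pairs of similar oxygens without regiocontrol. The forward coupling has to join a hindered, electron-rich alkyne with an electron-rich bromide.

7 to 6. The terminal alkyne comes from the aldehyde 6 by one-carbon homologation. The aldehyde carbon becomes C3 and the added carbon becomes C2. The position between the two ortho oxygens is thus fixed by the starting aldehyde and needs no selective aromatic substitution.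

6 to 5 to 4. The two oxygens ortho to the formyl group are told apart by their surroundings. The one next to the ring hydrogen is the future O1 and takes the migrating acetal. The one next to the prenyl group is the future C4 oxygen and takes a benzyl group.

4 to 2 and 3, 2 to 1, and 9 to 8. The prenyl group is attached to the ring carbon between a hydroxyl and the methoxy group of the symmetric aldehyde 2, where both open positions are equivalent. Compound 2 comes from 1 by methylation of the one hydroxyl that is not hydrogen-bonded to the formyl group. Compound 9 comes from 8 by double benzylation.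

**Alternatives that were turned down**

Alternative 1: Ring A built onto a furan by a Danheiser benzannulation.
- Disconnection: four bonds of ring A are cut (C3a–C4, C4–C5, C6–C7, C7–C7a).
- Forward key step: the furyl diazo ketone A2 is irradiated with the methoxy alkyne A3. Wolff rearrangement gives a furyl ketene, which adds to the alkyne in a [2+2] manner. Four-electron ring opening and six-electron ring closure on warming then give the phenol A1.
- For it: the C4 hydroxyl is born free and the C6 methoxy group and the C5 chain arrive with the alkyne. The oxygen pattern of ring A therefore needs no selective protection. On this point it is stronger than the chosen route, which depends on a selective methylation, a C-prenylation and a selective acetal formation.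
- Against it: A2 is a trisubstituted furan that itself needs several steps. A3 is a sensitive alkynyl ether. The photochemical step must tolerate a furan and benzyl ethers. C3 emerges as an ester, so a reduction and an oxidation are still needed.
- Comparison: the chosen strategy starts from a cheap aldehyde, avoids photochemistry and diazo compounds, and delivers the C3 carbon one oxidation away from the aldehyde in a shorter sequence.

Alternative 2: Late introduction of the ring B ortho oxygen by anodic lactonisation.
- Disconnection: the C2'–O bond is cut.
- Forward key step: the benzofuran-3-carboxylic acid A5 is electrolysed at a carbon anode, so that the carboxylate oxygen attacks the unsubstituted C2' and closes the six-membered lactone of the coumestan A4.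
- For it: ring B can be carried without its ortho oxygen, and the lactone masks the 2' oxygen and the C3 carbonyl carbon together. The idea of one group serving two positions is as attractive as in the chosen route.
- Against it: ring A and the benzyl ethers are more easily oxidised than ring B. C2' is meta to the 4' benzyloxy donor and so is not the favoured site of attack on an oxidised ring B. Decarboxylation competes. Afterwards the lactone must be half-reduced to the aldehyde level without over-reduction, and A5 needs a benzofuran synthesis of its own.
- Comparison: in the chosen route the 2' oxygen comes with commercial 8 and the only redox change at the C3 carbon is one oxidation.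

Alternative 3: Aryne annulation with a keto ester ylide.
- Disconnection: O1–C7a and C3–C3a are cut.
- Forward key step: fluoride releases the C3a–C7a aryne from the silyl triflate A7. The ketone oxygen of the iodonium ylide A8 adds at C7a, and the aryl anion at C3a takes the ylide carbon with loss of iodobenzene, giving the ester A6.
- For it: it is convergent, forms both bonds from the furan to ring A in one step, and the C4 benzyloxy group steers the oxygen to the distal aryne carbon. In convergence it equals the cross-coupling used here.
- Against it: A7 is a hexasubstituted benzene with adjacent silyl and triflate groups. Its regiocontrolled preparation would cost more steps than all of ring A in the chosen route. The tertiary alcohol must be carried as a benzyl ether that is hard to install. The regioselectivity of the aryne is eroded by its further substituents. C3 again arrives as an ester.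
- Comparison: the chosen strategy reaches its precursor 11 in few standard steps and leaves the risk in one ring-forming step.

Key step: step 9

Remark on the chemistry: the Markovnikov hydration is placed after the fragment coupling, because acid hydration next to a free phenol would close a chroman ring and radical hydration is better kept away from the aldehyde and the terminal alkyne.

**Steps**

Step 1
Reactants: 1 2,4,6-trihydroxybenzaldehyde
Product: 2 2,6-dihydroxy-4-methoxybenzaldehyde
Conditions: Me2SO4 (1.0 equiv), K2CO3 (1.0 equiv), acetone, 0 °C to rt
Reagents that add atoms: dimethyl sulfate, COS(=O)(=O)OC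
Why: Selective O-alkylation of a phenol; the 4-hydroxyl is para to the formyl group, not hydrogen-bonded and the most acidic, so one equivalent of base and of the hard methylating agent should methylate it while the two chelated ortho hydroxyls stay free.

Step 2
Reactants: 2 2,6-dihydroxy-4-methoxybenzaldehyde; 3 prenyl bromide (1-bromo-3-methylbut-2-ene)
Product: 4 2,6-dihydroxy-4-methoxy-3-(3-methylbut-2-en-1-yl)benzaldehyde
Conditions: 10% aq. KOH, 0 °C to rt
Reagents that add atoms: none
Why: C-alkylation of an ambident phenoxide; in water the oxygen is solvated and the soft allylic bromide should be taken by the ring carbon ortho to the phenoxide, and because C3 and C5 of 2 are equivalent only one mono-C-prenyl product can form.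

Step 3
Reactants: 4 2,6-dihydroxy-4-methoxy-3-(3-methylbut-2-en-1-yl)benzaldehyde
Product: 5 2-hydroxy-4-methoxy-6-(methoxymethoxy)-3-(3-methylbut-2-en-1-yl)benzaldehyde
Conditions: MOMCl (1.05 equiv), i-Pr2NEt, CH2Cl2, 0 °C
Reagents that add atoms: chloromethyl methyl ether, COCCl
Why: Selective acetal protection of a phenol; the hydroxyl next to the ring hydrogen is the less hindered one and should react first, after which the hydroxyl flanked by the prenyl group stays locked in a hydrogen bond to the formyl oxygen.

Step 4
Reactants: 5 2-hydroxy-4-methoxy-6-(methoxymethoxy)-3-(3-methylbut-2-en-1-yl)benzaldehyde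
Product: 6 2-(benzyloxy)-4-methoxy-6-(methoxymethoxy)-3-(3-methylbut-2-en-1-yl)benzaldehyde
Conditions: BnBr, K2CO3, n-Bu4NI (cat.), DMF, 60 °C
Reagents that add atoms: benzyl bromide, BrCc1ccccc1
Why: Williamson ether synthesis; the chelated, hindered phenol needs a polar solvent and warming, and the aldehyde, the acetal and the alkene are inert to carbonate base.

Step 5
Reactants: 6 2-(benzyloxy)-4-methoxy-6-(methoxymethoxy)-3-(3-methylbut-2-en-1-yl)benzaldehyde
Product: 7 3-(benzyloxy)-4-ethynyl-1-methoxy-5-(methoxymethoxy)-2-(3-methylbut-2-en-1-yl)benzene
Conditions: dimethyl (1-diazo-2-oxopropyl)phosphonate, K2CO3, MeOH/THF, 0 °C to rt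
Reagents that add atoms: dimethyl (1-diazo-2-oxopropyl)phosphonate, COP(=O)(OC)C(=[N+]=[N-])C(C)=O
Why: Ohira–Bestmann alkynylation (Seyferth–Gilbert homologation); the aldehyde has no enolisable position, the mild carbonate conditions spare the acetal, the benzyl ether and the prenyl group, and the alkylidene carbene rearranges to the alkyne faster than it can react elsewhere.

Step 6
Reactants: 8 4-bromoresorcinol
Product: 9 2,4-bis(benzyloxy)-1-bromobenzene
Conditions: BnBr (2.2 equiv), K2CO3, acetone, reflux
Reagents that add atoms: benzyl bromide, BrCc1ccccc1
Why: Double Williamson ether synthesis on two unhindered phenols; the aryl bromide is inert under these conditions.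

Step 7
Reactants: 7 3-(benzyloxy)-4-ethynyl-1-methoxy-5-(methoxymethoxy)-2-(3-methylbut-2-en-1-yl)benzene; 9 2,4-bis(benzyloxy)-1-bromobenzene
Product: 10 3-(benzyloxy)-4-{[2,4-bis(benzyloxy)phenyl]ethynyl}-1-methoxy-5-(methoxymethoxy)-2-(3-methylbut-2-en-1-yl)benzene
Conditions: PdCl2(MeCN)2 (3 mol %), XPhos (9 mol %), Cs2CO3, MeCN, 80 °C, slow addition of 7
Reagents that add atoms: none
Why: Copper-free Sonogashira coupling; the bulky electron-rich biarylphosphine lets zerovalent palladium insert into the electron-rich, ortho-substituted aryl bromide, and leaving out copper suppresses oxidative homocoupling of the electron-rich alkyne.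

Step 8
Reactants: 10 3-(benzyloxy)-4-{[2,4-bis(benzyloxy)phenyl]ethynyl}-1-methoxy-5-(methoxymethoxy)-2-(3-methylbut-2-en-1-yl)benzene
Product: 11 4-[2-(benzyloxy)-3-{[2,4-bis(benzyloxy)phenyl]ethynyl}-6-methoxy-4-(methoxymethoxy)phenyl]-2-methylbutan-2-ol
Conditions: Co(acac)2 (20 mol %), PhSiH3, O2 (1 atm), THF, rt
Reagents that add atoms: dioxygen, O=O
Why: Mukaiyama hydration; a cobalt hydride transfers a hydrogen atom to the less substituted alkene carbon, the tertiary radical is trapped by oxygen and reduced to the Markovnikov alcohol, and the acid-free conditions should leave the acetal, the benzyl ethers and the hindered diaryl alkyne untouched.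

Step 9
Reactants: 11 4-[2-(benzyloxy)-3-{[2,4-bis(benzyloxy)phenyl]ethynyl}-6-methoxy-4-(methoxymethoxy)phenyl]-2-methylbutan-2-ol
Product: 12 4-[4-(benzyloxy)-2-[2,4-bis(benzyloxy)phenyl]-6-methoxy-3-(methoxymethyl)benzofuran-5-yl]-2-methylbutan-2-ol
Conditions: PtCl2 (10 mol %), CO (1 atm), toluene, 60 °C
Reagents that add atoms: none
Why: PtCl2, made more electrophilic by CO, binds the triple bond, and the acetal oxygen on the neighbouring ring carbon adds anti to the metal at the alkyne carbon that bears ring B, which forms O1–C2 and gives an oxonium vinylplatinum species. The oxonium releases the methoxymethyl cation, the platinum-bearing C3 captures it to form the C3–CH2OMe bond, and loss of PtCl2 gives the benzofuran. The closest known reaction type is the PtCl2-catalysed carboalkoxylation of ortho-alkynylphenyl acetals to 3-(alkoxymethyl)benzofurans. The furan ring closes in a 5-endo-dig mode, the only one the ortho tether allows, so the oxygen must end on C2 and the metal on C3. No stereocentre is formed. The first selectivity needed is among three ether oxygens ortho to the alkyne: addition of an ether oxygen is reversible, and only the acetal oxonium can shed a stabilised oxocarbenium ion at this temperature, whereas benzyl transfer needs more forcing conditions, so the temperature is held as low as conversion allows. The second is carbon–carbon bond formation over protodemetalation, which dry toluene and the hindered, remote position of the tertiary alcohol should favour.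

Step 10
Reactants: 12 4-[4-(benzyloxy)-2-[2,4-bis(benzyloxy)phenyl]-6-methoxy-3-(methoxymethyl)benzofuran-5-yl]-2-methylbutan-2-ol
Product: 13 4-(benzyloxy)-2-[2,4-bis(benzyloxy)phenyl]-5-(3-hydroxy-3-methylbutyl)-6-methoxybenzofuran-3-carbaldehyde
Conditions: DDQ (1.5 equiv), CH2Cl2/H2O (10:1), 0 °C to rt
Reagents that add atoms: water, O
Why: DDQ oxidation of an electron-rich benzylic methyl ether; hydride abstraction gives a cation stabilised by the methoxy oxygen, by O1 through the C2–C3 double bond and by the C2 aryl group, water adds and the hemiacetal loses methanol, while the C5 methylene lacks the oxygen on carbon and plain benzyl ethers react far more slowly.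

Step 11
Reactants: 13 4-(benzyloxy)-2-[2,4-bis(benzyloxy)phenyl]-5-(3-hydroxy-3-methylbutyl)-6-methoxybenzofuran-3-carbaldehyde
Product: 14 2-(2,4-dihydroxyphenyl)-4-hydroxy-5-(3-hydroxy-3-methylbutyl)-6-methoxybenzofuran-3-carbaldehyde (ebenfuran V)
Conditions: H2 (1 atm), 10% Pd/C, EtOAc, rt, stopped after uptake of three equivalents
Reagents that add atoms: none
Why: Hydrogenolysis of three aryl benzyl ethers; the aldehyde is a vinylogous formate conjugated with O1 and the furan double bond is tetrasubstituted, so both should be reduced much more slowly than the benzyl–oxygen bonds are cleaved, and the methyl ether and the tertiary alcohol are inert.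

**Compound list**

1 | 2,4,6-trihydroxybenzaldehyde | O=Cc1c(O)cc(O)cc1O | starting material
2 | 2,6-dihydroxy-4-methoxybenzaldehyde | COc1cc(O)c(C=O)c(O)c1 | intermediate
3 | prenyl bromide (1-bromo-3-methylbut-2-ene) | CC(C)=CCBr | starting material
4 | 2,6-dihydroxy-4-methoxy-3-(3-methylbut-2-en-1-yl)benzaldehyde | COc1cc(O)c(C=O)c(O)c1CC=C(C)C | intermediate
5 | 2-hydroxy-4-methoxy-6-(methoxymethoxy)-3-(3-methylbut-2-en-1-yl)benzaldehyde | COCOc1cc(OC)c(CC=C(C)C)c(O)c1C=O | intermediate
6 | 2-(benzyloxy)-4-methoxy-6-(methoxymethoxy)-3-(3-methylbut-2-en-1-yl)benzaldehyde | COCOc1cc(OC)c(CC=C(C)C)c(OCc2ccccc2)c1C=O | intermediate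
7 | 3-(benzyloxy)-4-ethynyl-1-methoxy-5-(methoxymethoxy)-2-(3-methylbut-2-en-1-yl)benzene | COCOc1cc(OC)c(CC=C(C)C)c(OCc2ccccc2)c1C#C | intermediate
8 | 4-bromoresorcinol | Oc1ccc(Br)c(O)c1 | starting material
9 | 2,4-bis(benzyloxy)-1-bromobenzene | Brc1ccc(OCc2ccccc2)cc1OCc1ccccc1 | intermediate
10 | 3-(benzyloxy)-4-{[2,4-bis(benzyloxy)phenyl]ethynyl}-1-methoxy-5-(methoxymethoxy)-2-(3-methylbut-2-en-1-yl)benzene | COCOc1cc(OC)c(CC=C(C)C)c(OCc2ccccc2)c1C#Cc1ccc(OCc2ccccc2)cc1OCc1ccccc1 | intermediate
11 | 4-[2-(benzyloxy)-3-{[2,4-bis(benzyloxy)phenyl]ethynyl}-6-methoxy-4-(methoxymethoxy)phenyl]-2-methylbutan-2-ol | COCOc1cc(OC)c(CCC(C)(C)O)c(OCc2ccccc2)c1C#Cc1ccc(OCc2ccccc2)cc1OCc1ccccc1 | intermediate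
12 | 4-[4-(benzyloxy)-2-[2,4-bis(benzyloxy)phenyl]-6-methoxy-3-(methoxymethyl)benzofuran-5-yl]-2-methylbutan-2-ol | COCc1c(-c2ccc(OCc3ccccc3)cc2OCc2ccccc2)oc2cc(OC)c(CCC(C)(C)O)c(OCc3ccccc3)c12 | intermediate
13 | 4-(benzyloxy)-2-[2,4-bis(benzyloxy)phenyl]-5-(3-hydroxy-3-methylbutyl)-6-methoxybenzofuran-3-carbaldehyde | O=Cc1c(-c2ccc(OCc3ccccc3)cc2OCc2ccccc2)oc2cc(OC)c(CCC(C)(C)O)c(OCc3ccccc3)c12 | intermediate
14 | 2-(2,4-dihydroxyphenyl)-4-hydroxy-5-(3-hydroxy-3-methylbutyl)-6-methoxybenzofuran-3-carbaldehyde (ebenfuran V) | COc1cc2oc(-c3ccc(O)cc3O)c(C=O)c2c(O)c1CCC(C)(C)O | target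

**Step count and risk**

Total step count: 11. Longest linear sequence: 10 steps (steps 1 to 5 and 7 to 11, from 1 to 14); step 6 prepares the ring B fragment.

Step 9 (key step). Two processes may compete with the wanted shift. One is cyclisation through a benzyl ether oxygen with transfer of the benzyl group, since the C4 and C2' benzyloxy groups also sit ortho to the alkyne. The other is protonation of the vinylplatinum intermediate with loss of the methoxymethyl group to the tertiary alcohol or to traces of water, which would leave C3 unsubstituted. The fallback separates ring closure from carbon transfer and sets out from 11. Catalytic HCl in MeOH removes the acetal and gives 3-(benzyloxy)-2-{[2,4-bis(benzyloxy)phenyl]ethynyl}-4-(3-hydroxy-3-methylbutyl)-5-methoxyphenol F1. Iodine and NaHCO3 in MeCN then effect a 5-endo-dig iodocyclisation of the phenol to 4-[4-(benzyloxy)-2-[2,4-bis(benzyloxy)phenyl]-3-iodo-6-methoxybenzofuran-5-yl]-2-methylbutan-2-ol F2. Iodine–magnesium exchange with excess i-PrMgCl·LiCl in THF at −20 °C, the first equivalent being consumed by the tertiary alcohol, gives the chloromagnesium alkoxide of the 3-(chloromagnesio)benzofuran F3. F3 is not isolated and is quenched with DMF. The fallback comes back to the route at 13 and also bypasses step 10.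

Step 2. O-alkylation and double alkylation may erode the share of the mono-C-prenyl product, because 2 has only two acidic hydroxyls and ring carbons of moderate nucleophilicity. The fallback sets out from 2 and fixes the position by a sigmatropic shift. Allyl bromide and K2CO3 in acetone give 2-(allyloxy)-6-hydroxy-4-methoxybenzaldehyde F4. Aromatic Claisen rearrangement in N,N-diethylaniline at about 190 °C gives 3-allyl-2,6-dihydroxy-4-methoxybenzaldehyde F5; ortho and para migration lead to the same compound by symmetry. Olefin cross-metathesis with 2-methylbut-2-ene and the second-generation Grubbs catalyst in CH2Cl2 at 40 °C converts the allyl into the prenyl group. The fallback comes back to the route at 4.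

Step 10. Over-oxidation at the C5 benzylic methylene, slow oxidative loss of a benzyl ether, or stalling at partial conversion may occur, because the whole molecule is electron-rich. The fallback sets out from 12 and replaces hydride abstraction by substitution followed by alcohol oxidation. Dilute aqueous acid in THF exchanges the methoxy group of the vinylogous acetal for a hydroxyl and gives 4-[4-(benzyloxy)-2-[2,4-bis(benzyloxy)phenyl]-3-(hydroxymethyl)-6-methoxybenzofuran-5-yl]-2-methylbutan-2-ol F6. MnO2 in CH2Cl2 then oxidises only the hetero-benzylic primary alcohol. The fallback comes back to the route at 13.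

Step 11. Reduction of the aldehyde, or incomplete cleavage of the hindered C4 benzyl ether while the catalyst is kept mild, may occur. The fallback sets out from 13 and masks the aldehyde first. Trimethyl orthoformate with catalytic pyridinium p-toluenesulfonate in MeOH gives 4-[4-(benzyloxy)-2-[2,4-bis(benzyloxy)phenyl]-3-(dimethoxymethyl)-6-methoxybenzofuran-5-yl]-2-methylbutan-2-ol F7. Hydrogenolysis over Pd/C in EtOAc with a trace of Et3N gives 4-[3-(dimethoxymethyl)-4-hydroxy-5-(3-hydroxy-3-methylbutyl)-6-methoxybenzofuran-2-yl]benzene-1,3-diol F8. F8 is hydrolysed without purification by AcOH/H2O/THF at rt, conditions too mild to close a chroman. The fallback comes back to the route at 14.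

**Further compounds**

F1 | step 9 | 3-(benzyloxy)-2-{[2,4-bis(benzyloxy)phenyl]ethynyl}-4-(3-hydroxy-3-methylbutyl)-5-methoxyphenol | Oc1cc(OC)c(CCC(C)(C)O)c(OCc2ccccc2)c1C#Cc1ccc(OCc2ccccc2)cc1OCc1ccccc1
F2 | step 9 | 4-[4-(benzyloxy)-2-[2,4-bis(benzyloxy)phenyl]-3-iodo-6-methoxybenzofuran-5-yl]-2-methylbutan-2-ol | Ic1c(-c2ccc(OCc3ccccc3)cc2OCc2ccccc2)oc2cc(OC)c(CCC(C)(C)O)c(OCc3ccccc3)c12
F3 | step 9 | chloromagnesium alkoxide of the 3-(chloromagnesio)benzofuran, [4-(benzyloxy)-2-[2,4-bis(benzyloxy)phenyl]-5-{3-[(chloromagnesio)oxy]-3-methylbutyl}-6-methoxybenzofuran-3-yl]magnesium chloride | Cl[Mg]c1c(-c2ccc(OCc3ccccc3)cc2OCc2ccccc2)oc2cc(OC)c(CCC(C)(C)O[Mg]Cl)c(OCc3ccccc3)c12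
F4 | step 2 | 2-(allyloxy)-6-hydroxy-4-methoxybenzaldehyde | C=CCOc1cc(OC)cc(O)c1C=O
F5 | step 2 | 3-allyl-2,6-dihydroxy-4-methoxybenzaldehyde | C=CCc1c(OC)cc(O)c(C=O)c1O
F6 | step 10 | 4-[4-(benzyloxy)-2-[2,4-bis(benzyloxy)phenyl]-3-(hydroxymethyl)-6-methoxybenzofuran-5-yl]-2-methylbutan-2-ol | OCc1c(-c2ccc(OCc3ccccc3)cc2OCc2ccccc2)oc2cc(OC)c(CCC(C)(C)O)c(OCc3ccccc3)c12
F7 | step 11 | 4-[4-(benzyloxy)-2-[2,4-bis(benzyloxy)phenyl]-3-(dimethoxymethyl)-6-methoxybenzofuran-5-yl]-2-methylbutan-2-ol | COC(OC)c1c(-c2ccc(OCc3ccccc3)cc2OCc2ccccc2)oc2cc(OC)c(CCC(C)(C)O)c(OCc3ccccc3)c12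
F8 | step 11 | 4-[3-(dimethoxymethyl)-4-hydroxy-5-(3-hydroxy-3-methylbutyl)-6-methoxybenzofuran-2-yl]benzene-1,3-diol | COC(OC)c1c(-c2ccc(O)cc2O)oc2cc(OC)c(CCC(C)(C)O)c(O)c12
A1 | alternative 1 | methyl 2-[2,4-bis(benzyloxy)phenyl]-4-hydroxy-6-methoxy-5-[3-methyl-3-(triethylsilyloxy)butyl]benzofuran-3-carboxylate | COC(=O)c1c(-c2ccc(OCc3ccccc3)cc2OCc2ccccc2)oc2cc(OC)c(CCC(C)(C)O[Si](CC)(CC)CC)c(O)c12
A2 | alternative 1 | methyl 2-[2,4-bis(benzyloxy)phenyl]-5-(2-diazoacetyl)furan-3-carboxylate | COC(=O)c1cc(C(=O)C=[N+]=[N-])oc1-c1ccc(OCc2ccccc2)cc1OCc1ccccc1
A3 | alternative 1 | triethyl[(6-methoxy-2-methylhex-5-yn-2-yl)oxy]silane | COC#CCCC(C)(C)O[Si](CC)(CC)CC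
A4 | alternative 2 | 3,7-bis(benzyloxy)-8-(3-hydroxy-3-methylbutyl)-9-methoxy-6H-benzofuro[3,2-c]chromen-6-one | COc1cc2oc3-c4ccc(OCc5ccccc5)cc4OC(=O)c3c2c(OCc2ccccc2)c1CCC(C)(C)O
A5 | alternative 2 | 4-(benzyloxy)-2-[4-(benzyloxy)phenyl]-5-(3-hydroxy-3-methylbutyl)-6-methoxybenzofuran-3-carboxylic acid | OC(=O)c1c(-c2ccc(OCc3ccccc3)cc2)oc2cc(OC)c(CCC(C)(C)O)c(OCc3ccccc3)c12
A6 | alternative 3 | methyl 4-(benzyloxy)-5-[3-(benzyloxy)-3-methylbutyl]-2-[2,4-bis(benzyloxy)phenyl]-6-methoxybenzofuran-3-carboxylate | COC(=O)c1c(-c2ccc(OCc3ccccc3)cc2OCc2ccccc2)oc2cc(OC)c(CCC(C)(C)OCc3ccccc3)c(OCc3ccccc3)c12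
A7 | alternative 3 | 3-(benzyloxy)-4-[3-(benzyloxy)-3-methylbutyl]-5-methoxy-2-(trimethylsilyl)phenyl trifluoromethanesulfonate | C[Si](C)(C)c1c(OS(=O)(=O)C(F)(F)F)cc(OC)c(CCC(C)(C)OCc2ccccc2)c1OCc1ccccc1
A8 | alternative 3 | methyl 3-[2,4-bis(benzyloxy)phenyl]-3-oxo-2-(phenyl-λ3-iodanylidene)propanoate | COC(=O)[C-]([I+]c1ccccc1)C(=O)c1ccc(OCc2ccccc2)cc1OCc1ccccc1
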